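The runs stem from a simulated flask for substances that don't exist, and the scatter is random.

A one-step world has a single clock, but in the north-west run at 4.00 h the substrate has fallen to 21.9% while target stands at 4.2%, so we must follow where the substrate goes on its way.

in all of them: substrate 0.25 M

| charge | coupling partner | second reagent | third reagent | remark | time |
|---|---|---|---|---|---|
| north-west | 1.2 equiv | 1.8 equiv | 1.8 equiv | run made earlier |  |
| north | 1.2 equiv | 2.5 equiv | 1.8 equiv | run made earlier |  |
| west | 1.2 equiv | 4 equiv | 1.8 equiv | run made earlier |  |
| alder | 1.20 equiv (fed, over 12 h) | 1.80 equiv | 1.80 equiv | all else is in the flask from the start; the feed brings no volume worth counting | 20 h |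
| elm | 1.20 equiv | 1.80 equiv | 1.80 equiv | everything together at the start | 20 h |
| ash | 1.20 equiv | 1.80 equiv (fed, over 12 h) | 1.80 equiv | all else is in the flask from the start; the feed brings no volume worth counting | 20 h |
| cedar | 1.20 equiv | 1.80 equiv (fed, over 3.0 h) | 1.80 equiv | all else is in the flask from the start; the feed brings no volume worth counting | 20 h |
| oak | 1.20 equiv | 1.80 equiv (in portions, 2, over 12 h) | 1.80 equiv | first portion at the start, last at 12 h | 20 h |

- north-west (time / h: target / %, substrate / %): 1.00: 1.4, 61.2; 1.50: 0, 50.0; 2.50: 4.1, 33.3; 4.00: 4.2, 21.9; 8.00: 19.1, 6.3; 12.0: 28.8, 2.6
- north (time / h: target / %, substrate / %): 1.33: 1.6, 50.0; 4.00: 6.6, 17.2; 8.00: 19.3, 5.5; 10.0: 27.0, 3.0; 15.0: 40.4, 0.2; 20.0: 46.9, 1.3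
- west (time / h: target / %, substrate / %): 1.33: 0.8, 44.0; 4.00: 7.6, 10.9; 8.00: 23.5, 1.1; 10.0: 28.9, 0.9; 15.0: 41.2, 1.0; 20.0: 44.2, 0.7

(scatter of a reading: 1 percentage point)

* which flask leads in amount of target, in percent of the substrate charged ("all alike" within 1.5 percentage points) (alder / elm / ash / cedar / oak / all alike)
* how much target is there at the end, in percent of the substrate charged: alder
* how much target is there at the end, in percent of the substrate charged: elm
* how much target is there at the end, in percent of the substrate charged: ash
* how much target is there at the end, in percent of the substrate charged: cedar
* how much target is there at the end, in percent of the substrate charged: oak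

- what is said of target includes crystals
- crystals is a solid; its amount is given per volume of the solution
- what was read earlier has a scatter of 1 percentage point, one standard deviation
- candidate steps: crystals <-> target; substrate + second reagent -> side product; substrate + coupling partner -> intermediate A; third reagent + intermediate B -> target; third reagent + target -> over-reaction product; second reagent + intermediate A -> intermediate B

1. We count turnovers of substrate first, treating its loss as pseudo-first-order: in the north-west run it reads 50.0% at 1.50 h, a loss rate of 0.462 h⁻¹, and in the west run, with more second reagent, it reads 44.0% at 1.33 h, a rate of 0.617 h⁻¹, both carrying the scatter of the readings.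

2. Substrate has two exits, one with coupling partner towards intermediate A and target, the other with second reagent to side product. The extra rate per extra equivalent of second reagent, scaled to 1.8 equiv, puts the side exit at 0.127 h⁻¹ and leaves 0.335 h⁻¹ for the coupling exit. With both charged from the start, as in elm, the side exit therefore starts at 0.379 of the coupling exit, a selectivity factor, and, holding that ratio through the run, we expect elm to lose 27.5% of its substrate to side product.

3. The ratio of the two exits follows [second reagent]/[coupling partner], so a feed of coupling partner shifts it. In alder, with [second reagent] counted at its charge, the exits stand level when [coupling partner] reaches 0.379 of its full charge, and a steady feed over 12 h brings that much in 4.55 h if none of the coupling partner is counted as consumed: this is the parity time, the time before which, so reckoned, the side exit leads.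

4. Our own reckoning is a judgement from that: we take alder's side share as 50.0%, and, assuming similar amounts still held in the intermediates, we expect alder's target to end 23 percentage points below elm's.

5. The forecast, made from the same runs, names cedar as leader and gives alder 30% (22% to 38%), elm 45% (41% to 49%), ash 48% (38% to 58%), cedar 51% (45% to 58%) and oak 45% (37% to 53%), holding for alder that “starving the coupling partner favours the side reaction”. Its gap between elm and alder is 15 points, which differs from ours.

6. The flasks end at alder 21.8%, elm 44.7%, ash 45.4%, cedar 48.7% and oak 39.1%, so cedar leads.

    crystals ⇌ target, rate k1*(cs1 - [target]) while solid is left; crystals form when [target] > cs1 (solubility = 12.0 mM, k = 120 h⁻¹)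
    substrate + second reagent → side product (k = 0.280 M⁻¹ h⁻¹)
    substrate + coupling partner → intermediate A (k = 1.40 M⁻¹ h⁻¹)
    third reagent + intermediate B → target (k = 0.460 M⁻¹ h⁻¹)
    third reagent + target → over-reaction product (k = 0.120 M⁻¹ h⁻¹)
    second reagent + intermediate A → intermediate B (k = 0.380 M⁻¹ h⁻¹)

7. In alder at 2.74 h, inside the parity time of 4.55 h, the side step uses substrate at 1.6 times the rate of the coupling step, and by 10.0 h it has 95% of its turnover up to 20 h behind it, while alder ends with 52.7% side product against 27.8% in elm and with target 23 points lower than elm. The neighbour of alder charged with 4.80 equiv of coupling partner has a parity time of 1.14 h, shorter than alder's, and it ends with 32.8% side product and 40.1% target.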